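The earlier runs and the new flask were computed with made-up constants; the scatter is artificial.

Add the X and Q readings of each late sample and subtract the sum from the charge. What is missing is the number to follow in these flasks.

| flask | X | remark | time |
|---|---|---|---|
| red | 0.18 M | run made earlier |  |
| violet | 0.56 M | run made earlier |  |
| ochre | 1.6 M | run made earlier |  |
| ash | 0.20 M |  | 20 min |
| elm | 0.40 M |  | 20 min |
| cedar | 0.80 M |  | 20 min |
| alder | 1.5 M |  | 20 min |

| run | time / min | Q / % | X / % |
|---|---|---|---|
| red | 1.50 | 47.8 | 49.3 |
| red | 3.00 | 63.2 | 34.4 |
| red | 6.00 | 71.2 | 27.5 |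
| red | 10.0 | 72.4 | 27.3 |
| red | 20.0 | 72.1 | 25.5 |
| violet | 4.00 | 66.5 | 31.4 |
| violet | 8.00 | 71.6 | 26.8 |
| violet | 12.0 | 72.1 | 28.0 |
| violet | 15.0 | 72.4 | 25.7 |
| violet | 20.0 | 70.9 | 27.1 |
| ochre | 4.00 | 61.1 | 30.2 |
| ochre | 8.00 | 68.1 | 27.0 |
| ochre | 12.0 | 67.7 | 25.6 |
| ochre | 15.0 | 70.1 | 27.0 |
| ochre | 20.0 | 69.8 | 26.9 |

(each reading ± 1 percentage point)

- "hardly changes" means that all values lie within two and a half points (for a concentration: within two and a half percent of the largest)

* amount of Q at the end, in percent of the X charged for ash, elm, cedar, alder, in this order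
* how the row runs (falls all the way / rises, then falls / hardly changes / rises all the way / falls, then rises)

From 8.00 min on, violet and ochre look flat, yet their means don't seem to go together: X stands at 26.9% in violet and 26.6% in ochre, while Q stands at 71.8% against 68.9%. Nearly equal X readings with unequal Q readings look wrong for a plain balance of X and Q. But the gap in the sum is 1.3 percentage points in violet and 4.4 points in ochre, and Q's share of X plus Q is 72.7% in violet and 72.1% in ochre. With that split, ochre's gap, wider than violet's, should take 0.85 points from X and 2.3 points from Q, against a scatter of 1 point on a single reading.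

Now work in powers of ten. From violet to ochre the logarithm to base ten of the charge rises by 0.456 and that of the gap by 0.518. Their ratio, 1.14, is the apparent order of the gap in the charge; it is a rough reading, since both gaps carry the scatter. I scale ochre's gap to each new charge with this order and give Q violet's share of the rest. That yields 72.4%, 72.1%, 71.3% and 69.7%. The spread is 2.7 points against the 2.5 points allowed, so I commit, narrowly, to a steady fall.

The forecast gives 72%, 72%, 71.5% and 70%, and its shape is "hardly changes", with a holding species that it calls “negligible at or below 0.56 M”. We part on the shape.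

The flask gives 72.5%, 72.0%, 71.1% and 69.6%: the row falls all the way, so the forecast's values stand within the margin and its shape does not.

    2 X ⇌ L (K = 0.230 M⁻¹, k = 0.580 M⁻¹ min⁻¹)
    X ⇌ Q (K = 2.70, k = 0.536 min⁻¹)

Alder ends with 4.59% of its charge as L, the open dimer, each L counting as two X in that percentage. Taken with the order 1.14 from cedar's 2.55% down to the elm charge, L comes to 1.16%, and elm ends with 1.31%.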